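Both rings are L-quinates (mirror image of the natural acid). Everything rests on disconnecting the C3A–O and C4A–O bonds of ring A, whose cis-diol (O3A, O4A) lies trans to the one differentiated oxygen, O5A. A single OsO4 syn-dihydroxylation of the C3A=C4A olefin in the assembled dimer, anti to the allylic O5A silyl ether, sets both stereocentres and completes the oxygenation pattern. The precursor is the O1B ester of a protected ring B L-quinate (4,5-bisacetal, 4-methoxybenzyl ester) with 1-hydroxy-5-silyloxycyclohex-3-ene-1-carboxylic acid, its tertiary C1A hydroxyl left free. Both halves come from D-quinic acid by inversion at C3 and excision, then reinstatement, of the 4,5-diol.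

Key step: step 14

Assumption: the SMILES is taken as drawn; both cyclohexane rings are then (3S,5S), the L-quinate series, so each differs from D-quinic acid at C3 and C5. Ring A is the acyl quinate and ring B the quinate acylated at O1B. Compounds 2–6 keep the D-quinate numbering; the carbon numbered C3 there becomes C5 of the L-series (C5A or C5B).

Step 1
Reactants: 1 D-(−)-quinic acid
Product: 2 methyl D-quinate 4,5-O-(2,3-dimethoxybutane-2,3-diyl) bisacetal (1-OH and axial 3-OH free)
Conditions: 2,3-butanedione, HC(OMe)3, 10-camphorsulfonic acid (cat.), MeOH, reflux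
Reagents that add atoms: 2,3-butanedione (CC(=O)C(C)=O); methanol (CO); trimethyl orthoformate (COC(OC)OC)
Why: Fischer esterification and thermodynamically controlled bisacetalisation (butane-2,3-diacetal protection) pick out the only trans-diequatorial 1,2-diol, O4/O5, with both acetal methoxy groups axial, leaving the ring stereocentres untouched.

Step 2
Reactants: 2 methyl D-quinate 4,5-bisacetal
Product: 3 methyl 3-dehydroquinate 4,5-bisacetal (3-ketone)
Conditions: Dess–Martin periodinane, CH2Cl2, 0 °C → rt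
Reagents that add atoms: none
Why: Dess–Martin oxidation of the only secondary alcohol; the tertiary C1 alcohol cannot be oxidised and the near-neutral medium avoids β-elimination of the C1 hydroxyl from the β-hydroxy ketone.

Step 3
Reactants: 3 methyl 3-dehydroquinate 4,5-bisacetal
Product: 4 methyl 3-epi-quinate 4,5-bisacetal (3-OH equatorial and trans to 1-OH)
Conditions: Me4NBH(OAc)3, MeCN/AcOH (1:1), −25 °C
Reagents that add atoms: none
Why: Evans–Saksena hydroxyl-directed reduction: the axial C1 hydroxyl binds the triacetoxyborohydride and delivers hydride to the same face of the C3 carbonyl, so the new C3 hydroxyl is equatorial and trans to O1, which inverts C3 (the future C5 of both rings).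

Step 4
Reactants: 4 methyl 3-epi-quinate 4,5-bisacetal
Product: 5 3-O-tert-butyldiphenylsilyl (TBDPS) ether of 4
Conditions: t-BuPh2SiCl, imidazole, DMF, rt
Reagents that add atoms: tert-butyl(chloro)diphenylsilane (CC(C)(C)[Si](Cl)(c1ccccc1)c1ccccc1)
Why: Silylation of the only secondary hydroxyl (the tertiary α-hydroxy ester does not react with the bulky chlorosilane); the TBDPS ether is chosen because it survives aqueous trifluoroacetic acid and does not migrate.

Step 5
Reactants: 5 3-O-TBDPS bisacetal
Product: 6 methyl 3-O-TBDPS-3-epi-quinate (free trans-4,5-diol; O3/O4/O5 all-trans)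
Conditions: CF3CO2H/H2O (9:1), rt, 30 min
Reagents that add atoms: none
Why: Standard acid hydrolysis of the butane-2,3-diacetal; the silyl tag on O3 is what keeps the otherwise meso all-trans triol chiral, so a group that neither cleaves nor migrates under acid is essential.

Step 6
Reactants: 6 methyl 3-O-TBDPS-3-epi-quinate
Product: 7 methyl (1R,5S)-5-(tert-butyldiphenylsilyloxy)-1-hydroxycyclohex-3-ene-1-carboxylate (silyloxy trans to 1-OH)
Conditions: PPh3, I2, imidazole, toluene, 110 °C
Reagents that add atoms: none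
Why: Garegg–Samuelsson olefination of a trans-diequatorial vicinal diol (double activation by the iodophosphonium reagent, then iodide-induced reductive elimination); no stereocentre is made and the hindered tertiary alcohol is not activated.

Step 7
Reactants: 7 methyl 5-silyloxy-1-hydroxycyclohex-3-enecarboxylate
Product: 8 (1R,5S)-5-(tert-butyldiphenylsilyloxy)-1-hydroxycyclohex-3-ene-1-carboxylic acid (ring A acid)
Conditions: LiOH, THF/MeOH/H2O, rt; then aq. HCl to pH 3, 0 °C
Reagents that add atoms: lithium hydroxide ([Li+].[OH-])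
Why: Saponification of the methyl ester of an α-hydroxy ester; the secondary TBDPS ether is stable to LiOH at room temperature and no stereocentre is touched.

Step 8
Reactants: 7 methyl 5-silyloxy-1-hydroxycyclohex-3-enecarboxylate
Product: 9 methyl 5-O-TBDPS-L-quinate (3-OH and 4-OH cis to 1-OH; trans to O5)
Conditions: OsO4 (cat.), N-methylmorpholine N-oxide, acetone/H2O (5:1), rt
Reagents that add atoms: osmium tetroxide (O=[Os](=O)(=O)=O); N-methylmorpholine N-oxide (C[N+]1([O-])CCOCC1); water (O)
Why: Upjohn dihydroxylation, the same reaction as the key step on the monomer: suprafacial [3+2] addition of OsO4 anti to the allylic silyloxy group gives the cis-diol trans to O5, i.e. the L-quinate pattern, and so sets C3 and C4 of ring B.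

Step 9
Reactants: 9 methyl 5-O-TBDPS-L-quinate
Product: 10 methyl L-quinate
Conditions: NH4F, MeOH, 55 °C
Reagents that add atoms: none
Why: Fluoride cleavage of the silyl ether under neutral conditions in methanol, which also keeps the carboxyl as its methyl ester.

Step 10
Reactants: 10 methyl L-quinate
Product: 11 methyl L-quinate 4,5-O-(2,3-dimethoxybutane-2,3-diyl) bisacetal (enantiomer of 2)
Conditions: 2,3-butanedione, HC(OMe)3, 10-camphorsulfonic acid (cat.), MeOH, reflux
Reagents that add atoms: 2,3-butanedione (CC(=O)C(C)=O); methanol (CO); trimethyl orthoformate (COC(OC)OC)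
Why: Same bisacetalisation as in step 1 in the mirror-image series: only O4/O5 are trans-diequatorial, so O3 and O1 stay free and the acetal carbons become (2R,3R).

Step 11
Reactants: 11 methyl L-quinate 4,5-bisacetal
Product: 13 4-methoxybenzyl (PMB) L-quinate 4,5-bisacetal, via cesium carboxylate 12 (not isolated)
Conditions: CsOH·H2O, MeOH/H2O, rt; evaporate; 4-MeOC6H4CH2Cl, DMF, rt
Reagents that add atoms: cesium hydroxide ([Cs+].[OH-]); 4-methoxybenzyl chloride (COc1ccc(CCl)cc1)
Why: Saponification then SN2 alkylation of the cesium carboxylate, which is far more nucleophilic than the secondary and tertiary hydroxyls; the PMB ester can be removed at the end by acid together with the acetals.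

Step 12
Reactants: 13 PMB L-quinate 4,5-bisacetal
Product: 14 3-O-(2-methoxypropan-2-yl) ether of 13 (ring B alcohol; only the tertiary 1-OH free)
Conditions: 2-methoxypropene, pyridinium p-toluenesulfonate (cat.), CH2Cl2, 0 °C
Reagents that add atoms: 2-methoxypropene (COC(C)=C)
Why: Acid-catalysed addition of the secondary alcohol to the enol ether (mixed-ketal protection); the tertiary, ester-deactivated C1 hydroxyl is left free, and unlike a silyl ether this 1,3-syn-axial acetal cannot migrate to the neighbouring alkoxide in the next step.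

Step 13
Reactants: 8 ring A acid; 14 ring B alcohol
Product: 19 dimer precursor (ring A C3A=C4A olefin; O5A TBDPS ether; C1A-OH and O3B-OH free; ring B 4,5-bisacetal PMB ester), via bis-trimethylsilyl derivative 15 (not isolated), via acid chloride 16 (not isolated), via lithium alkoxide 17 (not isolated), via masked ester 18 (not isolated)
Conditions: 8: HN(SiMe3)2, Me3SiCl (cat.), 60 °C, evaporate; (COCl)2, N,N-dimethylformamide (cat.), CH2Cl2, 0 °C, evaporate. 14: LiN(SiMe3)2, THF, −78 °C; add the acid chloride, −78 → 0 °C; then citric acid, MeOH, rt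
Reagents that add atoms: none
Why: Acylation of a preformed lithium tertiary alkoxide by an acid chloride, the standard way to esterify hindered tertiary alcohols: the hydroxy acid is transiently bis-silylated and its silyl ester converted to the acid chloride under neutral conditions, there is no α-hydrogen for ketene formation, and mild acid methanolysis then frees the C1A and O3B hydroxyls without touching any stereocentre.

Step 14
Reactants: 19 dimer precursor
Product: 20 dimer with the ring A 3A,4A-cis-diol trans to O5A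
Conditions: OsO4 (5 mol %), N-methylmorpholine N-oxide, acetone/H2O (5:1), rt
Reagents that add atoms: osmium tetroxide (O=[Os](=O)(=O)=O); N-methylmorpholine N-oxide (C[N+]1([O-])CCOCC1); water (O)
Why: OsO4 adds suprafacially to the C3A=C4A olefin in a concerted [3+2] cycloaddition to give a hexavalent osmium glycolate, which water hydrolyses to the cis-diol while the N-oxide returns the metal to OsO4 (Upjohn dihydroxylation of a cyclohexene bearing an allylic oxygen, the reaction already run on monomer 7 in step 8). No ring is closed. C3A and C4A are both fixed by the face of attack, which is controlled by the allylic C5A stereocentre: the oxidant approaches anti to the bulky pseudo-equatorial O5A silyl ether, on the face of the C1A hydroxyl and away from the C1A ester that carries ring B. The step needs facial selectivity and chemoselectivity: the first is secured by the TBDPS ether and by the deliberately unmasked, small C1A hydroxyl (a silyl ether there would shield the required face, whereas the free hydroxyl can hydrogen-bond to the oxidant), the second by the absence of any other C=C bond, since the caffeoyl groups are attached only afterwards. Because the olefin is cis and the addition syn, the two new C–O bonds are cis to each other and trans to O5A, which is the L-quinate arrangement of ring A.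

Step 15
Reactants: 20 ring A diol dimer
Product: 21 3A,4A-O-isopropylidene derivative of 20
Conditions: 2,2-dimethoxypropane, pyridinium p-toluenesulfonate (cat.), acetone, rt
Reagents that add atoms: 2,2-dimethoxypropane (COC(C)(C)OC)
Why: Acid-catalysed transketalisation: only O3A/O4A form a cis-fused five-membered dioxolane, so the new diol is masked while the tertiary C1A hydroxyl and the hindered axial O3B hydroxyl stay free.

Step 16
Reactants: 21 acetonide dimer
Product: 22 acetonide dimer with free O5A-OH and O3B-OH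
Conditions: Bu4NF, AcOH (1:1), THF, rt → 40 °C
Reagents that add atoms: none
Why: Fluoride cleavage of the secondary TBDPS ether; buffering with acetic acid prevents alkoxide-driven migration of the inter-ring acyl group from O1B to the free O3B hydroxyl.

Step 17
Reactants: 23 caffeic acid
Product: 25 (E)-3-[3,4-bis(tert-butyldimethylsilyloxy)phenyl]prop-2-enoic acid, via tris-silyl compound 24 (not isolated)
Conditions: t-BuMe2SiCl (3.3 equiv), imidazole, DMF, rt; then AcOH/THF/H2O, rt
Reagents that add atoms: tert-butyl(chloro)dimethylsilane (CC(C)(C)[Si](C)(C)Cl)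
Why: Exhaustive silylation followed by selective hydrolysis of the labile silyl ester leaves the two phenolic silyl ethers; the E-olefin is untouched.

Step 18
Reactants: 22 diol dimer; 25 bis-silyl caffeic acid (2.5 equiv in all)
Product: 27 5A,3B-bis-O-[3,4-bis(tert-butyldimethylsilyloxy)cinnamoyl] derivative of 22, via acid chloride 26 (not isolated)
Conditions: 25 (2.5 equiv): (COCl)2, N,N-dimethylformamide (cat.), CH2Cl2, 0 °C → rt, evaporate; then 22 (1 equiv), pyridine, 4-(dimethylamino)pyridine (cat.), CH2Cl2, 0 °C → rt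
Reagents that add atoms: second equivalent of 3,4-bis-O-tert-butyldimethylsilyl caffeic acid 25 (O=C(O)/C=C/c1ccc(O[Si](C)(C)C(C)(C)C)c(O[Si](C)(C)C(C)(C)C)c1)
Why: Twofold acylation of the two secondary hydroxyls (O5A equatorial, O3B axial) by the acid chloride under 4-(dimethylamino)pyridine catalysis, one equivalent of the acyl donor being consumed at each oxygen; the tertiary C1A hydroxyl does not react and the E geometry of the cinnamoyl units is retained.

Step 19
Reactants: 27 protected bis-caffeoyl dimer
Product: 29 CNP0107948.1, via tetraphenol 28 (not isolated)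
Conditions: Et3N·3HF, THF, rt; evaporate; then CF3CO2H/H2O (9:1), anisole, 0 °C → rt
Reagents that add atoms: none
Why: Phenolic silyl ethers are cleaved by fluoride while every hydroxyl next to a caffeoyl ester is still masked (so acyl migration is impossible), then aqueous trifluoroacetic acid hydrolyses both acetals and cleaves the PMB ester by alkyl–oxygen fission (anisole traps the benzyl cation); the acidic medium keeps the caffeoyl groups at O5A and O3B.

Compound list
1 | D-(−)-quinic acid | O[C@@H]1C[C@](O)(C(=O)O)C[C@@H](O)[C@H]1O | starting material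
2 | methyl D-quinate 4,5-O-(2,3-dimethoxybutane-2,3-diyl) bisacetal, acetal carbons (2S,3S) | O[C@@]1(C(=O)OC)C[C@@H](O)[C@H]2O[C@](C)(OC)[C@@](C)(OC)O[C@@H]2C1 | intermediate
3 | methyl 3-dehydroquinate 4,5-bisacetal | O[C@@]1(C(=O)OC)CC(=O)[C@H]2O[C@](C)(OC)[C@@](C)(OC)O[C@@H]2C1 | intermediate
4 | methyl 3-epi-quinate 4,5-bisacetal (3-OH trans to 1-OH) | O[C@@]1(C(=O)OC)C[C@H](O)[C@H]2O[C@](C)(OC)[C@@](C)(OC)O[C@@H]2C1 | intermediate
5 | 3-O-TBDPS ether of 4 | O[C@@]1(C(=O)OC)C[C@H](O[Si](c3ccccc3)(c3ccccc3)C(C)(C)C)[C@H]2O[C@](C)(OC)[C@@](C)(OC)O[C@@H]2C1 | intermediate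
6 | methyl 3-O-TBDPS-3-epi-quinate (trans-4,5-diol) | O[C@@]1(C(=O)OC)C[C@H](O[Si](c2ccccc2)(c2ccccc2)C(C)(C)C)[C@@H](O)[C@H](O)C1 | intermediate
7 | methyl (1R,5S)-5-(tert-butyldiphenylsilyloxy)-1-hydroxycyclohex-3-ene-1-carboxylate | CC(C)(C)[Si](c1ccccc1)(c1ccccc1)O[C@H]2C[C@@](O)(C(=O)OC)CC=C2 | intermediate
8 | (1R,5S)-5-(tert-butyldiphenylsilyloxy)-1-hydroxycyclohex-3-ene-1-carboxylic acid | CC(C)(C)[Si](c1ccccc1)(c1ccccc1)O[C@H]2C[C@@](O)(C(=O)O)CC=C2 | intermediate
9 | methyl 5-O-TBDPS-L-quinate | CC(C)(C)[Si](c1ccccc1)(c1ccccc1)O[C@H]2C[C@@](O)(C(=O)OC)C[C@H](O)[C@@H]2O | intermediate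
10 | methyl L-quinate | O[C@]1(C(=O)OC)C[C@H](O)[C@H](O)[C@@H](O)C1 | intermediate
11 | methyl L-quinate 4,5-O-(2,3-dimethoxybutane-2,3-diyl) bisacetal, acetal carbons (2R,3R) | O[C@]1(C(=O)OC)C[C@H](O)[C@@H]2O[C@@](C)(OC)[C@](C)(OC)O[C@H]2C1 | intermediate
12 | cesium carboxylate of 11 | O[C@]1(C(=O)[O-])C[C@H](O)[C@@H]2O[C@@](C)(OC)[C@](C)(OC)O[C@H]2C1.[Cs+] | intermediate
13 | 4-methoxybenzyl L-quinate 4,5-bisacetal | O[C@]1(C(=O)OCc3ccc(OC)cc3)C[C@H](O)[C@@H]2O[C@@](C)(OC)[C@](C)(OC)O[C@H]2C1 | intermediate
14 | 3-O-(2-methoxypropan-2-yl) ether of 13 | O[C@]1(C(=O)OCc3ccc(OC)cc3)C[C@H](OC(C)(C)OC)[C@@H]2O[C@@](C)(OC)[C@](C)(OC)O[C@H]2C1 | intermediate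
15 | trimethylsilyl ester of the 1-O-trimethylsilyl ether of 8 | CC(C)(C)[Si](c1ccccc1)(c1ccccc1)O[C@H]2C[C@@](O[Si](C)(C)C)(C(=O)O[Si](C)(C)C)CC=C2 | intermediate
16 | 1-O-trimethylsilyl acid chloride of 8 | CC(C)(C)[Si](c1ccccc1)(c1ccccc1)O[C@H]2C[C@@](O[Si](C)(C)C)(C(=O)Cl)CC=C2 | intermediate
17 | lithium 1-alkoxide of 14 | [Li+].[O-][C@]1(C(=O)OCc3ccc(OC)cc3)C[C@H](OC(C)(C)OC)[C@@H]2O[C@@](C)(OC)[C@](C)(OC)O[C@H]2C1 | intermediate
18 | O1B ester of 14 with the acyl group of 16 (C1A-OSiMe3; O3B methoxypropyl ether) | CC(C)(C)[Si](c5ccccc5)(c6ccccc6)O[C@H]1C[C@@](O[Si](C)(C)C)(C(=O)O[C@]2(C(=O)OCc3ccc(OC)cc3)C[C@H](OC(C)(C)OC)[C@@H]4O[C@@](C)(OC)[C@](C)(OC)O[C@H]4C2)CC=C1 | intermediate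
19 | dimer precursor: ring A C3A=C4A olefin, O5A TBDPS ether, C1A-OH and O3B-OH free, ring B 4,5-bisacetal PMB ester | CC(C)(C)[Si](c5ccccc5)(c6ccccc6)O[C@H]1C[C@@](O)(C(=O)O[C@]2(C(=O)OCc3ccc(OC)cc3)C[C@H](O)[C@@H]4O[C@@](C)(OC)[C@](C)(OC)O[C@H]4C2)CC=C1 | intermediate
20 | dimer with ring A 3A,4A-cis-diol trans to O5A | CC(C)(C)[Si](c5ccccc5)(c6ccccc6)O[C@H]1C[C@@](O)(C(=O)O[C@]2(C(=O)OCc3ccc(OC)cc3)C[C@H](O)[C@@H]4O[C@@](C)(OC)[C@](C)(OC)O[C@H]4C2)C[C@H](O)[C@@H]1O | intermediate
21 | 3A,4A-O-isopropylidene derivative of 20 | CC(C)(C)[Si](c5ccccc5)(c6ccccc6)O[C@H]1C[C@@](O)(C(=O)O[C@]2(C(=O)OCc3ccc(OC)cc3)C[C@H](O)[C@@H]4O[C@@](C)(OC)[C@](C)(OC)O[C@H]4C2)C[C@@H]7OC(C)(C)O[C@H]17 | intermediate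
22 | O5A-desilylated 21 (free O5A-OH and O3B-OH) | O[C@H]1C[C@@](O)(C(=O)O[C@]2(C(=O)OCc3ccc(OC)cc3)C[C@H](O)[C@@H]4O[C@@](C)(OC)[C@](C)(OC)O[C@H]4C2)C[C@@H]7OC(C)(C)O[C@H]17 | intermediate
23 | caffeic acid | O=C(O)/C=C/c1ccc(O)c(O)c1 | starting material
24 | tert-butyldimethylsilyl (E)-3-[3,4-bis(tert-butyldimethylsilyloxy)phenyl]prop-2-enoate | CC(C)(C)[Si](C)(C)OC(=O)/C=C/c1ccc(O[Si](C)(C)C(C)(C)C)c(O[Si](C)(C)C(C)(C)C)c1 | intermediate
25 | (E)-3-[3,4-bis(tert-butyldimethylsilyloxy)phenyl]prop-2-enoic acid | O=C(O)/C=C/c1ccc(O[Si](C)(C)C(C)(C)C)c(O[Si](C)(C)C(C)(C)C)c1 | intermediate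
26 | (E)-3-[3,4-bis(tert-butyldimethylsilyloxy)phenyl]prop-2-enoyl chloride | O=C(Cl)/C=C/c1ccc(O[Si](C)(C)C(C)(C)C)c(O[Si](C)(C)C(C)(C)C)c1 | intermediate
27 | 5A,3B-bis-O-[3,4-bis(tert-butyldimethylsilyloxy)cinnamoyl] derivative of 22 | O=C(/C=C/c8ccc(O[Si](C)(C)C(C)(C)C)c(O[Si](C)(C)C(C)(C)C)c8)O[C@H]1C[C@@](O)(C(=O)O[C@]2(C(=O)OCc3ccc(OC)cc3)C[C@H](OC(=O)/C=C/c5ccc(O[Si](C)(C)C(C)(C)C)c(O[Si](C)(C)C(C)(C)C)c5)[C@@H]4O[C@@](C)(OC)[C@](C)(OC)O[C@H]4C2)C[C@@H]7OC(C)(C)O[C@H]17 | intermediate
28 | tetraphenol: 27 without the four aryl silyl ethers | O=C(/C=C/c8ccc(O)c(O)c8)O[C@H]1C[C@@](O)(C(=O)O[C@]2(C(=O)OCc3ccc(OC)cc3)C[C@H](OC(=O)/C=C/c5ccc(O)c(O)c5)[C@@H]4O[C@@](C)(OC)[C@](C)(OC)O[C@H]4C2)C[C@@H]7OC(C)(C)O[C@H]17 | intermediate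
29 | CNP0107948.1 | O=C(/C=C/c1ccc(O)c(O)c1)O[C@H]1C[C@@](O)(C(=O)O[C@]2(C(=O)O)C[C@H](OC(=O)/C=C/c3ccc(O)c(O)c3)[C@H](O)[C@@H](O)C2)C[C@H](O)[C@@H]1O | target

Total step count: 19. Longest linear sequence: 17 steps (steps 1–6, 8–16, 18 and 19, from D-quinic acid through ring B).

Steps most likely to fail

Step 13 (ester between two tertiary centres). Acylation of the congested lithium alkoxide 17 (O1B is axial, with a syn-axial substituent on O3B) may be too slow. The acid chloride would then be consumed by adventitious nucleophiles, or the alkoxide would exchange with the PMB ester of a second molecule. The fallback makes the bond intramolecularly and sets out from 11 and 8. Cesium carboxylate 12 (no O3B protection, no PMB ester yet) is treated with acid chloride 16 in DMF/CH2Cl2 at 0 °C, where the unhindered carboxylate should give the mixed anhydride F1 of the two acids. With Et3N and catalytic 4-(dimethylamino)pyridine the geminal O1B hydroxyl then attacks the ring A carbonyl through a five-membered transition state, which should give the O1B-acylated ring B acid F2 as its carboxylate. This is the known O-acylation of tertiary α-hydroxy acids by acid chlorides; the axial O3B hydroxyl cannot reach the anhydride. 4-Methoxybenzyl chloride added to the same flask alkylates the carboxylate to the PMB ester F3 of that acid, and citric acid in methanol removes the trimethylsilyl ether. The route is rejoined at 19.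

Step 14 (key dihydroxylation). Facial selectivity may erode in the dimer, because the axial C1A substituent sits on the face that must be attacked, and the 3A,4A-bis-epimer would be hard to separate at this size. The fallback forms the two C–O bonds before the coupling and sets out from 9, the product of the same oxidation on monomer 7, which can be purified at that stage. 2,2-Dimethoxypropane and pyridinium p-toluenesulfonate should give the acetonide methyl ester F4 of the monomer, and LiOH then gives the acetonide acid F5 from it. Silylation with HN(SiMe3)2 gives the bis-trimethylsilyl derivative F6 of that acid, and (COCl)2 with catalytic N,N-dimethylformamide converts it into the acid chloride F7 for the coupling. This acylates lithium alkoxide 17 to the masked ester F8 of the two rings. Citric acid in methanol removes the trimethylsilyl and methoxypropyl groups, and the route is rejoined at 21.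

Step 6 (Garegg–Samuelsson olefination). Double activation of the trans-diol next to the bulky silyl ether may stall at the iodohydrin or epoxide stage, or the C5 hydroxyl may lactonise onto the ester at 110 °C. The fallback sets out from 6: MsCl and pyridine at 0 °C give the 4,5-di-O-methanesulfonate F9 of the diol, which is reduced with NaI and zinc dust in DMF at 120 °C (Tipson–Cohen elimination). The route is rejoined at 7.

Further compounds
F1 | step 13 | mixed anhydride of the ring B carboxyl of 12 with the acyl group of 16 | CC(C)(C)[Si](c5ccccc5)(c6ccccc6)O[C@H]1C[C@@](O[Si](C)(C)C)(C(=O)OC(=O)[C@@]2(O)C[C@H](O)[C@@H]4O[C@@](C)(OC)[C@](C)(OC)O[C@H]4C2)CC=C1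
F2 | step 13 | O1B-acylated ring B carboxylic acid (C1A-OSiMe3; O3B-OH free) | CC(C)(C)[Si](c5ccccc5)(c6ccccc6)O[C@H]1C[C@@](O[Si](C)(C)C)(C(=O)O[C@]2(C(=O)O)C[C@H](O)[C@@H]4O[C@@](C)(OC)[C@](C)(OC)O[C@H]4C2)CC=C1
F3 | step 13 | 4-methoxybenzyl ester of F2 | CC(C)(C)[Si](c5ccccc5)(c6ccccc6)O[C@H]1C[C@@](O[Si](C)(C)C)(C(=O)O[C@]2(C(=O)OCc3ccc(OC)cc3)C[C@H](O)[C@@H]4O[C@@](C)(OC)[C@](C)(OC)O[C@H]4C2)CC=C1
F4 | step 14 | methyl 5-O-TBDPS-3,4-O-isopropylidene-L-quinate | CC(C)(C)[Si](c5ccccc5)(c6ccccc6)O[C@H]1C[C@@](O)(C(=O)OC)C[C@@H]7OC(C)(C)O[C@H]17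
F5 | step 14 | 5-O-TBDPS-3,4-O-isopropylidene-L-quinic acid | CC(C)(C)[Si](c5ccccc5)(c6ccccc6)O[C@H]1C[C@@](O)(C(=O)O)C[C@@H]7OC(C)(C)O[C@H]17
F6 | step 14 | trimethylsilyl ester of the 1-O-trimethylsilyl ether of F5 | CC(C)(C)[Si](c5ccccc5)(c6ccccc6)O[C@H]1C[C@@](O[Si](C)(C)C)(C(=O)O[Si](C)(C)C)C[C@@H]7OC(C)(C)O[C@H]17
F7 | step 14 | 1-O-trimethylsilyl acid chloride of F5 | CC(C)(C)[Si](c5ccccc5)(c6ccccc6)O[C@H]1C[C@@](O[Si](C)(C)C)(C(=O)Cl)C[C@@H]7OC(C)(C)O[C@H]17
F8 | step 14 | O1B ester of 14 with the acyl group of F7 (C1A-OSiMe3; O3B methoxypropyl ether) | CC(C)(C)[Si](c5ccccc5)(c6ccccc6)O[C@H]1C[C@@](O[Si](C)(C)C)(C(=O)O[C@]2(C(=O)OCc3ccc(OC)cc3)C[C@H](OC(C)(C)OC)[C@@H]4O[C@@](C)(OC)[C@](C)(OC)O[C@H]4C2)C[C@@H]7OC(C)(C)O[C@H]17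
F9 | step 6 | 4,5-di-O-methanesulfonate of 6 | O[C@@]1(C(=O)OC)C[C@H](O[Si](c2ccccc2)(c2ccccc2)C(C)(C)C)[C@@H](OS(C)(=O)=O)[C@H](OS(C)(=O)=O)C1
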